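**Plan**

- The retrosynthesis first swaps the 5'-acetate back to a MOM ether and the three free phenols back to benzyl ethers. It then cuts the three C–O bonds of ring A (O1–C8a, C5–O, C7–O). O1, the 5-oxygen and the 7-oxygen lie ortho, ortho and para to the C4 carbonyl on ring A, which is the substitution pattern a 2,4,6-trifluorobenzoyl group activates.
- The resulting open 2-methoxy-1,3-diketone is cut at C3–C4 into 2,4,6-trifluorobenzoyl chloride and a B-ring ω-methoxyacetophenone. That ketone is cut at C1'–C2 into an aryl bromide and the Weinreb amide of methoxyacetic acid; the bromide traces back to vanillin.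
- Forward: the B ring is oxygenated and brominated, the chain is joined (C1'–C2, then C3–C4), the pyranone ring C closes onto the preformed fluorinated A ring, and both remaining fluorines become benzyloxy groups in the same flask.
- Endgame: MOM off, acetate on, three benzyl ethers off.
- Stereochemistry: none to set.

Key step: step 7

Remark: the target has no stereocentre and no configurationally stable axis, so the SMILES describes one achiral compound and the route needs no stereocontrol.

**Route**

Step 1
Reactants: 1 vanillin (4-hydroxy-3-methoxybenzaldehyde)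
Product: 2 3-methoxy-4-(methoxymethoxy)benzaldehyde
Conditions: MOMCl, i-Pr2NEt, CH2Cl2, 0 °C → rt
Reagents that add atoms: chloromethyl methyl ether, COCCl
Why: O-alkylation of an acidic phenol with an α-chloro ether (MOM protection) should be clean and gives the one oxygen that must later be unmasked separately from the benzyl ethers.

Step 2
Reactants: 2 3-methoxy-4-(methoxymethoxy)benzaldehyde
Product: 4 3-methoxy-4-(methoxymethoxy)phenol, via aryl formate 3 (not isolated)
Conditions: mCPBA, CH2Cl2, 0 °C → rt; then K2CO3 (cat.), MeOH, rt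
Reagents that add atoms: meta-chloroperoxybenzoic acid, OOC(=O)c1cccc(Cl)c1
Why: In this Baeyer–Villiger (Dakin-type) oxidation the electron-rich aryl group, carrying a para-alkoxy donor, should migrate in preference to hydride, and mild methanolysis of the formate should free the phenol without touching the MOM acetal.

Step 3
Reactants: 4 3-methoxy-4-(methoxymethoxy)phenol
Product: 5 4-(benzyloxy)-2-methoxy-1-(methoxymethoxy)benzene
Conditions: BnBr, K2CO3, DMF, rt
Reagents that add atoms: benzyl bromide, BrCc1ccccc1
Why: Williamson etherification of the phenoxide caps the future 2'-oxygen as a benzyl ether, which is base-stable and leaves with the other benzyl groups at the end.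

Step 4
Reactants: 5 4-(benzyloxy)-2-methoxy-1-(methoxymethoxy)benzene
Product: 6 1-(benzyloxy)-2-bromo-5-methoxy-4-(methoxymethoxy)benzene
Conditions: NBS, MeCN, 0 °C
Reagents that add atoms: N-bromosuccinimide, O=C1CCC(=O)N1Br
Why: Electrophilic aromatic bromination should go to the carbon para to the methoxy group and ortho to the benzyloxy group, the most activated and least hindered site, as in 1,2,4-trialkoxybenzenes; the conditions are neutral, so the MOM group should survive.

Step 5
Reactants: 6 1-(benzyloxy)-2-bromo-5-methoxy-4-(methoxymethoxy)benzene; 7 N,2-dimethoxy-N-methylacetamide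
Product: 9 1-[2-(benzyloxy)-4-methoxy-5-(methoxymethoxy)phenyl]-2-methoxyethan-1-one, via aryllithium 8 (not isolated)
Conditions: n-BuLi, THF, −78 °C; then 7, −78 → 0 °C; aq. NH4Cl
Reagents that add atoms: N,2-dimethoxy-N-methylacetamide (7), COCC(=O)N(C)OC
Why: Bromine–lithium exchange is faster than any directed deprotonation at −78 °C, and the N-methoxy-N-methylamide stops the addition at the ketone oxidation level (Weinreb ketone synthesis), so the ω-methoxy ketone arrives with the C3 methoxy group already in place.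

Step 6
Reactants: 9 1-[2-(benzyloxy)-4-methoxy-5-(methoxymethoxy)phenyl]-2-methoxyethan-1-one; 10 2,4,6-trifluorobenzoyl chloride
Product: 12 1-[2-(benzyloxy)-4-methoxy-5-(methoxymethoxy)phenyl]-2-methoxy-3-(2,4,6-trifluorophenyl)propane-1,3-dione (drawn as its chelated enol), via lithium enolate 11 (not isolated)
Conditions: LiHMDS (2.1 equiv), THF, −78 °C; then 10, −78 → 0 °C; aq. NH4Cl
Reagents that add atoms: 2,4,6-trifluorobenzoyl chloride (10), O=C(Cl)c1c(F)cc(F)cc1F
Why: Crossed Claisen-type C-acylation of a lithium ketone enolate with an aroyl chloride; the second equivalent of base takes up the more acidic diketone as it forms, and at −78 °C acyl substitution should be far faster than any attack on the C–F bonds.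

Step 7
Reactants: 12 1-[2-(benzyloxy)-4-methoxy-5-(methoxymethoxy)phenyl]-2-methoxy-3-(2,4,6-trifluorophenyl)propane-1,3-dione; 13 benzyl alcohol
Product: 17 5,7-bis(benzyloxy)-2-[2-(benzyloxy)-4-methoxy-5-(methoxymethoxy)phenyl]-3-methoxy-4H-chromen-4-one, via sodium enolate 14 (not isolated), via 5,7-difluoroflavone 15 (not isolated), via 7-benzyloxy-5-fluoroflavone 16 (not isolated)
Conditions: NaH (1.1 equiv), THF–DMF, 0 → 50 °C; then BnONa (2.6 equiv, from 13 + NaH in THF), 50–65 °C
Reagents that add atoms: benzyl alcohol (13), OCc1ccccc1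
Why: Sodium hydride gives the diketonate 14, whose B-side enolate oxygen adds to an ortho C–F carbon of the trifluorobenzoyl ring and expels fluoride through a Meisenheimer anion delocalised into the C4 carbonyl, forming O1–C8a and the chromone 15. The closest known reactions are the base-mediated SNAr cyclisation of 1-(2-fluoroaryl)-1,3-diketones to chromones and the alkoxide substitution of fluorochromones. The pyranone ring closes in a six-membered, formally 6-endo-trig addition–elimination, the attacked ring carbon being β to the C4 carbonyl as in an oxa-Michael addition. In 15 the C4 carbonyl still stands para to C7–F and ortho to C5–F, so benzyloxide should replace both, most likely C7 first (16) and then C5. Only the B-side oxygen can reach an ortho carbon (the other oxygen and the central carbon would have to form four-membered rings), the two ortho fluorines are equivalent by symmetry, the 2'-oxygen is blocked as its benzyl ether, and benzyloxide is withheld until the ring has closed so that it cannot cleave the open diketone. No stereocentre is formed.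

Step 8
Reactants: 17 5,7-bis(benzyloxy)-2-[2-(benzyloxy)-4-methoxy-5-(methoxymethoxy)phenyl]-3-methoxy-4H-chromen-4-one
Product: 18 5,7-bis(benzyloxy)-2-[2-(benzyloxy)-5-hydroxy-4-methoxyphenyl]-3-methoxy-4H-chromen-4-one
Conditions: HCl (1.25 M in MeOH), THF, 40 °C
Reagents that add atoms: none
Why: Acid-catalysed acetal exchange with methanol removes an aryl MOM ether under conditions that benzyl and methyl aryl ethers and the flavone core should tolerate, exposing only the 5'-hydroxyl.

Step 9
Reactants: 18 5,7-bis(benzyloxy)-2-[2-(benzyloxy)-5-hydroxy-4-methoxyphenyl]-3-methoxy-4H-chromen-4-one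
Product: 19 4-(benzyloxy)-5-[5,7-bis(benzyloxy)-3-methoxy-4-oxo-4H-chromen-2-yl]-2-methoxyphenyl acetate
Conditions: Ac2O, pyridine, DMAP (cat.), CH2Cl2, 0 °C → rt
Reagents that add atoms: acetic anhydride, CC(=O)OC(C)=O
Why: DMAP-catalysed O-acylation of the only free hydroxyl places the acetate at the 5'-oxygen and nowhere else.

Step 10
Reactants: 19 4-(benzyloxy)-5-[5,7-bis(benzyloxy)-3-methoxy-4-oxo-4H-chromen-2-yl]-2-methoxyphenyl acetate
Product: 20 5,7,2',5'-tetrahydroxy-3,4'-dimethoxyflavone 5'-acetate (5-(5,7-dihydroxy-3-methoxy-4-oxo-4H-chromen-2-yl)-4-hydroxy-2-methoxyphenyl acetate)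
Conditions: H2 (1 atm), 10% Pd/C, EtOAc–THF, rt
Reagents that add atoms: none
Why: Catalytic hydrogenolysis cleaves the three aryl benzyl ethers under neutral, non-nucleophilic conditions, so the aryl acetate, the methyl ethers and the flavone C2=C3 bond should remain; the acetate sits para to the freed 2'-hydroxyl and cannot migrate to it.

**Compound list**

1 | vanillin (4-hydroxy-3-methoxybenzaldehyde) | COc1cc(C=O)ccc1O | starting material
2 | 3-methoxy-4-(methoxymethoxy)benzaldehyde | COCOc1ccc(C=O)cc1OC | intermediate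
3 | 3-methoxy-4-(methoxymethoxy)phenyl formate | COCOc1ccc(OC=O)cc1OC | intermediate (not isolated)
4 | 3-methoxy-4-(methoxymethoxy)phenol | COCOc1ccc(O)cc1OC | intermediate
5 | 4-(benzyloxy)-2-methoxy-1-(methoxymethoxy)benzene | COCOc1ccc(OCc2ccccc2)cc1OC | intermediate
6 | 1-(benzyloxy)-2-bromo-5-methoxy-4-(methoxymethoxy)benzene | COCOc1cc(Br)c(OCc2ccccc2)cc1OC | intermediate
7 | N,2-dimethoxy-N-methylacetamide | COCC(=O)N(C)OC | starting material
8 | [2-(benzyloxy)-4-methoxy-5-(methoxymethoxy)phenyl]lithium | [Li]c1cc(OCOC)c(OC)cc1OCc1ccccc1 | intermediate (not isolated)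
9 | 1-[2-(benzyloxy)-4-methoxy-5-(methoxymethoxy)phenyl]-2-methoxyethan-1-one | COCC(=O)c1cc(OCOC)c(OC)cc1OCc1ccccc1 | intermediate
10 | 2,4,6-trifluorobenzoyl chloride | O=C(Cl)c1c(F)cc(F)cc1F | starting material
11 | lithium (Z)-enolate of 9 | [Li]O/C(=C\OC)c1cc(OCOC)c(OC)cc1OCc1ccccc1 | intermediate (not isolated)
12 | 1-[2-(benzyloxy)-4-methoxy-5-(methoxymethoxy)phenyl]-2-methoxy-3-(2,4,6-trifluorophenyl)propane-1,3-dione, drawn as the chelated (E)-enol; the diketo tautomer is in equilibrium and its C2 centre is configurationally labile | O/C(c1cc(OCOC)c(OC)cc1OCc1ccccc1)=C(OC)\C(=O)c1c(F)cc(F)cc1F | intermediate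
13 | benzyl alcohol | OCc1ccccc1 | starting material
14 | sodium enolate of 12 | [Na]O/C(c1cc(OCOC)c(OC)cc1OCc1ccccc1)=C(OC)\C(=O)c1c(F)cc(F)cc1F | intermediate (not isolated)
15 | 2-[2-(benzyloxy)-4-methoxy-5-(methoxymethoxy)phenyl]-5,7-difluoro-3-methoxy-4H-chromen-4-one | COc1c(-c2cc(OCOC)c(OC)cc2OCc2ccccc2)oc2cc(F)cc(F)c2c1=O | intermediate (not isolated)
16 | 7-(benzyloxy)-2-[2-(benzyloxy)-4-methoxy-5-(methoxymethoxy)phenyl]-5-fluoro-3-methoxy-4H-chromen-4-one | COc1c(-c2cc(OCOC)c(OC)cc2OCc2ccccc2)oc2cc(OCc3ccccc3)cc(F)c2c1=O | intermediate (not isolated)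
17 | 5,7-bis(benzyloxy)-2-[2-(benzyloxy)-4-methoxy-5-(methoxymethoxy)phenyl]-3-methoxy-4H-chromen-4-one | COc1c(-c2cc(OCOC)c(OC)cc2OCc2ccccc2)oc2cc(OCc3ccccc3)cc(OCc3ccccc3)c2c1=O | intermediate
18 | 5,7-bis(benzyloxy)-2-[2-(benzyloxy)-5-hydroxy-4-methoxyphenyl]-3-methoxy-4H-chromen-4-one | COc1c(-c2cc(O)c(OC)cc2OCc2ccccc2)oc2cc(OCc3ccccc3)cc(OCc3ccccc3)c2c1=O | intermediate
19 | 4-(benzyloxy)-5-[5,7-bis(benzyloxy)-3-methoxy-4-oxo-4H-chromen-2-yl]-2-methoxyphenyl acetate | COc1c(-c2cc(OC(C)=O)c(OC)cc2OCc2ccccc2)oc2cc(OCc3ccccc3)cc(OCc3ccccc3)c2c1=O | intermediate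
20 | 5,7,2',5'-tetrahydroxy-3,4'-dimethoxyflavone 5'-acetate | COc1cc(O)c(-c2oc3cc(O)cc(O)c3c(=O)c2OC)cc1OC(C)=O | target

**Step count**

Total: 10 steps. Longest linear sequence: 10 steps (1 → 20); 7, 10 and 13 are purchased and enter at steps 5, 6 and 7.

**Steps most likely to fail**

Step 7. The displacement of the C5 fluorine may stall once the 7-benzyloxy donor has deactivated the ring, or benzyloxide may add at C2 and open the pyranone. The fallback abandons fluoride displacement and builds ring C by a Baker–Venkataraman sequence on an A ring that already carries its oxygens. It sets out from 6: the aryllithium 8 is quenched with CO2 to give 2-(benzyloxy)-4-methoxy-5-(methoxymethoxy)benzoic acid F1. In parallel, Houben–Hoesch acylation of phloroglucinol with methoxyacetonitrile (ZnCl2, HCl, Et2O; then hot water) gives 2-methoxy-1-(2,4,6-trihydroxyphenyl)ethan-1-one F2. Benzylation with two equivalents of BnBr and K2CO3 in DMF spares the chelated hydroxyl and gives 1-[2,4-bis(benzyloxy)-6-hydroxyphenyl]-2-methoxyethan-1-one F3. EDC/DMAP coupling of F1 with F3 gives 3,5-bis(benzyloxy)-2-(2-methoxyacetyl)phenyl 2-(benzyloxy)-4-methoxy-5-(methoxymethoxy)benzoate F4. LiHMDS in THF then moves the aroyl group from oxygen to carbon to give 1-[2,4-bis(benzyloxy)-6-hydroxyphenyl]-3-[2-(benzyloxy)-4-methoxy-5-(methoxymethoxy)phenyl]-2-methoxypropane-1,3-dione F5. Cyclodehydration in methanolic HCl/THF, which also removes the MOM ether, comes back to the route at 18.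

Step 6. The enolate may be acylated on oxygen, or the product diketonate may be acylated a second time. The fallback replaces the acylation by an aldol addition and an oxidation. It sets out from 9: the lithium enolate 11 is added to 2,4,6-trifluorobenzaldehyde at −78 °C to give 1-[2-(benzyloxy)-4-methoxy-5-(methoxymethoxy)phenyl]-3-hydroxy-2-methoxy-3-(2,4,6-trifluorophenyl)propan-1-one F6, a mixture of racemic diastereomers that converge. Dess–Martin oxidation (NaHCO3, CH2Cl2) returns to the route at 12.

Step 8. The peri 5-O-benzyl ether, which is activated by the C4 carbonyl, may be lost together with the MOM group. The fallback makes this loss deliberate and relies on the hydrogen-bonded 5-hydroxyl being slow to acylate. It sets out from 17: concentrated HCl in acetic acid at about 40 °C removes both groups to give 7-(benzyloxy)-2-[2-(benzyloxy)-5-hydroxy-4-methoxyphenyl]-5-hydroxy-3-methoxy-4H-chromen-4-one F7. One equivalent of Ac2O in pyridine at 0 °C should acetylate only the unchelated 5'-hydroxyl, giving 4-(benzyloxy)-5-[7-(benzyloxy)-5-hydroxy-3-methoxy-4-oxo-4H-chromen-2-yl]-2-methoxyphenyl acetate F8. Hydrogenolysis as in step 10 comes back to the route at the target 20.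

**Further compounds**

F1 | step 7 | 2-(benzyloxy)-4-methoxy-5-(methoxymethoxy)benzoic acid | COCOc1cc(C(=O)O)c(OCc2ccccc2)cc1OC
F2 | step 7 | 2-methoxy-1-(2,4,6-trihydroxyphenyl)ethan-1-one | COCC(=O)c1c(O)cc(O)cc1O
F3 | step 7 | 1-[2,4-bis(benzyloxy)-6-hydroxyphenyl]-2-methoxyethan-1-one | COCC(=O)c1c(O)cc(OCc2ccccc2)cc1OCc1ccccc1
F4 | step 7 | 3,5-bis(benzyloxy)-2-(2-methoxyacetyl)phenyl 2-(benzyloxy)-4-methoxy-5-(methoxymethoxy)benzoate | COCC(=O)c1c(OC(=O)c2cc(OCOC)c(OC)cc2OCc2ccccc2)cc(OCc2ccccc2)cc1OCc1ccccc1
F5 | step 7 | 1-[2,4-bis(benzyloxy)-6-hydroxyphenyl]-3-[2-(benzyloxy)-4-methoxy-5-(methoxymethoxy)phenyl]-2-methoxypropane-1,3-dione (racemic, C2 labile) | COC(C(=O)c1cc(OCOC)c(OC)cc1OCc1ccccc1)C(=O)c1c(O)cc(OCc2ccccc2)cc1OCc1ccccc1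
F6 | step 6 | 1-[2-(benzyloxy)-4-methoxy-5-(methoxymethoxy)phenyl]-3-hydroxy-2-methoxy-3-(2,4,6-trifluorophenyl)propan-1-one (mixture of racemic diastereomers) | COC(C(O)c1c(F)cc(F)cc1F)C(=O)c1cc(OCOC)c(OC)cc1OCc1ccccc1
F7 | step 8 | 7-(benzyloxy)-2-[2-(benzyloxy)-5-hydroxy-4-methoxyphenyl]-5-hydroxy-3-methoxy-4H-chromen-4-one | COc1c(-c2cc(O)c(OC)cc2OCc2ccccc2)oc2cc(OCc3ccccc3)cc(O)c2c1=O
F8 | step 8 | 4-(benzyloxy)-5-[7-(benzyloxy)-5-hydroxy-3-methoxy-4-oxo-4H-chromen-2-yl]-2-methoxyphenyl acetate | COc1c(-c2cc(OC(C)=O)c(OC)cc2OCc2ccccc2)oc2cc(OCc3ccccc3)cc(O)c2c1=O
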